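A direct plan would take the nine core carbons and the C3–N centre from L-o-tyrosine A1. It would reduce, N-acylate and O-silylate it, then hydroxylate the phenol at its alkyl-bearing ortho carbon to give the o-quinol A2.
It would then epoxidise the enone, unmask the α-acylamino aldehyde A3, and close C4–C5 by a SmI2 epoxide-opening/aldol step to the bicyclic allylic diol A4. A hydroxyl-directed epoxidation would finish it.
Labels: C1 = C–OH bridgehead, C2 = CH2, C3 = CH–N, C4 and C6 = CH–OH on either side of the CH bridgehead C5, C7–C8 = epoxide with C8 on C1, C9 = C=O. Ring A = C1-C2-C3-C4-C5-C9, ring B = C1-C8-C7-C6-C5-C9.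
The weakest step would be the dearomatising hydroxylation. Water would have to add ortho instead of para, the remote C3 centre would hardly bias the new C1 centre, and A2 would dimerise by Diels–Alder reaction.
The silylation, desilylation and oxidation that lead to A3 would add length without complexity and would end in an epimerisable aldehyde.
The reductive aldol would need SmI2 to spare aldehyde, enone and enamide, and its C4 configuration would rest on an assumed chelate.

The nine core carbons hide a mirror plane through C1, C9 and C5 that exchanges ring A (C2–C3–C4) with ring B (C8–C7–C6), and every heteroatom except the C1–OH and C9=O lies on the convex (exo) face. The route therefore builds the bare, achiral diene 10 first: a twofold Pd-catalysed enolate alkenylation ties the methyl carbon (C5) of acyclic ketone 8 to two (Z)-vinyl iodide arms and closes both rings in one operation. Nitrogen and oxygen then arrive from outside, by a desymmetrising aminohydroxylation (C3, C4) and a singlet-oxygen ene/oxygen-transfer step (C6–C8). Phenol oxidation, amino aldehyde, SmI2 aldol and the silyl shuffle have no counterpart.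

Key step: step 6

Assumption: (DHQD)2PHAL is written for step 7. The usual mnemonic does not give the sense of induction on this cis-alkene, and the pseudo-enantiomeric (DHQ)2PHAL would be used if the sense proved opposite.
Remark: exo means the face of ring A or ring B that is turned away from the other ring.

Step 1
Reactants: 1 methyl 2,2-dimethoxypropanoate; 2 3-bromoprop-1-yne (propargyl bromide)
Product: 4 4-(1,1-dimethoxyethyl)hepta-1,6-diyn-4-ol, via propargylmagnesium bromide 3 (not isolated)
Conditions: 2 (2.6 equiv), Mg, HgCl2 (cat.), Et2O, 0 °C; then 1, −20 → 0 °C; aq. work-up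
Reagents that add atoms: none
Why: Double Grignard addition of the propargyl/allenyl magnesium reagent to the ester should give the tertiary carbinol (future C1) with two identical three-carbon arms, while the dimethyl ketal shields the future C9 carbonyl; no stereocentre arises because the arms are identical.

Step 2
Reactants: 4 4-(1,1-dimethoxyethyl)hepta-1,6-diyn-4-ol
Product: 5 4-(1,1-dimethoxyethyl)-1,7-diiodohepta-1,6-diyn-4-ol
Conditions: NIS (2.3 equiv), AgNO3 (10 mol %), acetone, rt, dark
Reagents that add atoms: N-iodosuccinimide, O=C1CCC(=O)N1I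
Why: Silver-catalysed electrophilic iodination of both terminal alkynes is a standard C(sp)–H iodination that should tolerate the tertiary alcohol and the ketal.

Step 3
Reactants: 5 4-(1,1-dimethoxyethyl)-1,7-diiodohepta-1,6-diyn-4-ol
Product: 6 (1Z,6Z)-4-(1,1-dimethoxyethyl)-1,7-diiodohepta-1,6-dien-4-ol
Conditions: 2-nitrobenzenesulfonohydrazide (NBSH, 5 equiv), Et3N, THF/iPrOH, rt
Reagents that add atoms: none
Why: Diimide reduction transfers H2 in a concerted syn fashion to each 1-iodoalkyne and should give the two (Z)-vinyl iodides, the only geometry that can later lie inside a six-membered ring.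

Step 4
Reactants: 6 (1Z,6Z)-4-(1,1-dimethoxyethyl)-1,7-diiodohepta-1,6-dien-4-ol
Product: 7 (5Z)-3-hydroxy-6-iodo-3-[(2Z)-3-iodoprop-2-en-1-yl]hex-5-en-2-one
Conditions: 1 M HCl, THF, rt
Reagents that add atoms: water, O
Why: Acid-catalysed ketal hydrolysis should unmask the methyl ketone (C9=O with C5 as CH3), the vinyl iodides being inert to dilute acid at room temperature.

Step 5
Reactants: 7 (5Z)-3-hydroxy-6-iodo-3-[(2Z)-3-iodoprop-2-en-1-yl]hex-5-en-2-one
Product: 8 (5Z)-6-iodo-3-[(2Z)-3-iodoprop-2-en-1-yl]-3-(methoxymethoxy)hex-5-en-2-one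
Conditions: MOMCl, iPr2NEt, Bu4NI (cat.), CH2Cl2, reflux
Reagents that add atoms: chloromethyl methyl ether, COCCl
Why: MOM ether formation (O-alkylation) blocks the tertiary α-ketol against α-ketol rearrangement and O-alkenylation under basic Pd conditions, and an acetal is preferred to a silyl ether because it cannot migrate to the enolate oxygen.

Step 6
Reactants: 8 (5Z)-6-iodo-3-[(2Z)-3-iodoprop-2-en-1-yl]-3-(methoxymethoxy)hex-5-en-2-one
Product: 10 5-(methoxymethoxy)bicyclo[3.3.1]nona-2,7-dien-9-one (route labels: C1–OMOM, C3=C4, C6=C7; achiral), via 2-[(2Z)-3-iodoprop-2-en-1-yl]-2-(methoxymethoxy)cyclohex-4-en-1-one 9 (not isolated)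
Conditions: Pd(PPh3)4 (15 mol %), KOPh (2.6 equiv), THF (0.01 M), 65 °C
Reagents that add atoms: none
Why: Oxidative addition of Pd(0) into one C(sp2)–I bond, exchange of iodide for the potassium enolate and C–C reductive elimination from a seven-membered C-bound palladacycle should join C5 to one arm and give the β,γ-unsaturated cyclohexenone 9, whose doubly activated C5–H is re-enolised to a dienolate that couples at its α-carbon with the second alkenyl-Pd, so that the C5–C4 and C5–C6 bonds are formed as sp3–sp2 bonds. The reaction type is the intramolecular Pd-catalysed alkenylation of ketone enolates with vinyl halides, which is established for bridged carbo- and azabicyclo[3.3.1]nonanes. Each ring closes in a 6-(enolendo) sense, the first as a monocycle and the second across the 1,3-diaxial positions of the first, and the (Z)-iodides place a cis-alkene in each ring. C1 and C5 become bridgeheads whose relative configuration is enforced by the bridge, and because both bridges are identical 10 keeps the mirror plane through C1, C9 and C5 and is achiral. Enolisation can only occur at C5 because C1 is quaternary, C- over O-alkenylation is the normal outcome of reductive elimination from Pd enolates, and over-reaction is excluded because the bridgehead C5–H of 10 cannot enolise (Bredt). The weak base KOPh and high dilution are needed to hold back anti-dehydroiodination of the (Z)-iodides and intermolecular coupling.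

Step 7
Reactants: 10 5-(methoxymethoxy)bicyclo[3.3.1]nona-2,7-dien-9-one
Product: 11 tert-butyl N-[(1R,3S,4R,5R)-4-hydroxy-1-(methoxymethoxy)-9-oxobicyclo[3.3.1]non-6-en-3-yl]carbamate (NHBoc on C3 and OH on C4 both exo, cis)
Conditions: BocNHOC(O)C6H4-4-Cl (1.0 equiv), K2OsO2(OH)4 (4 mol %), (DHQD)2PHAL (5 mol %), MeCN/H2O 8:1, 0 °C → rt
Reagents that add atoms: tert-butyl (4-chlorobenzoyloxy)carbamate, CC(C)(C)OC(=O)NOC(=O)c1ccc(Cl)cc1; water, O
Why: The Sharpless asymmetric aminohydroxylation in its base-free N-acyloxycarbamate variant adds BocN and O suprafacially to the only open (exo) face of one alkene, which sets C3 and C4 cis and exo with the bulkier N end on C3 (the alkene carbon remote from the bridgehead and the C9 carbonyl), while the cinchona ligand chooses between the two enantiotopic alkenes and so fixes C1, C3, C4 and C5 in the absolute sense at once, any minor enantiomer being consumed faster in a second aminohydroxylation.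

Step 8
Reactants: 11 tert-butyl N-[(1R,3S,4R,5R)-4-hydroxy-1-(methoxymethoxy)-9-oxobicyclo[3.3.1]non-6-en-3-yl]carbamate
Product: 12 (1R,3S,4R,5R)-3-amino-1,4-dihydroxybicyclo[3.3.1]non-6-en-9-one hydrochloride (route labels)
Conditions: HCl (3 M in MeOH), 40 °C
Reagents that add atoms: hydrogen chloride, Cl
Why: Acidolysis should remove the Boc group and the MOM acetal in one operation before any epoxide is present, and dehydration of the β-hydroxy ketone is excluded because C5 is a bridgehead, so no stereocentre is touched.

Step 9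
Reactants: 12 (1R,3S,4R,5R)-3-amino-1,4-dihydroxybicyclo[3.3.1]non-6-en-9-one hydrochloride; 13 (E)-dec-2-enoic acid
Product: 14 (2E)-N-[(1R,3S,4R,5R)-1,4-dihydroxy-9-oxobicyclo[3.3.1]non-6-en-3-yl]dec-2-enamide
Conditions: EDC·HCl, HOBt, iPr2NEt, CH2Cl2/DMF, 0 °C → rt
Reagents that add atoms: none
Why: Carbodiimide/HOBt amide coupling should acylate the amine in preference to the secondary and tertiary alcohols and bring in the (E)-enoyl chain without touching a stereocentre.

Step 10
Reactants: 14 (2E)-N-[(1R,3S,4R,5R)-1,4-dihydroxy-9-oxobicyclo[3.3.1]non-6-en-3-yl]dec-2-enamide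
Product: 16 target (route labels: C1 S, C3 S, C4 R, C5 S, C6 S, C7 S, C8 S), via (2E)-N-[(1S,2R,3S,5S,8R)-8-hydroperoxy-2,5-dihydroxy-9-oxobicyclo[3.3.1]non-6-en-3-yl]dec-2-enamide 15 (not isolated)
Conditions: O2, TPP (cat.), hν (Na lamp), Ti(OiPr)4 (20 mol %), 4 Å MS, CH2Cl2, −20 → 0 °C
Reagents that add atoms: oxygen, O=O
Why: A Schenck ene reaction of singlet oxygen on the exo face of C6=C7 can only abstract the axial exo H on C8 (abstraction at C5 would give an anti-Bredt alkene), so it should place OOH exo on C6 and move the alkene to C7=C8, and the Ti(IV)-catalysed oxygen transfer from the allylic hydroperoxide (direct epoxy-hydroxylation) then delivers the distal oxygen to the same exo face, setting C6, C7 and C8 all cis, while the electron-poor enamide alkene is inert to both electrophilic oxidants.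

Compound list
1 | methyl 2,2-dimethoxypropanoate | COC(=O)C(C)(OC)OC | starting material
2 | 3-bromoprop-1-yne (propargyl bromide) | C#CCBr | starting material
3 | propargylmagnesium bromide | C#CC[Mg]Br | intermediate
4 | 4-(1,1-dimethoxyethyl)hepta-1,6-diyn-4-ol | CC(OC)(OC)C(O)(CC#C)CC#C | intermediate
5 | 4-(1,1-dimethoxyethyl)-1,7-diiodohepta-1,6-diyn-4-ol | CC(OC)(OC)C(O)(CC#CI)CC#CI | intermediate
6 | (1Z,6Z)-4-(1,1-dimethoxyethyl)-1,7-diiodohepta-1,6-dien-4-ol | CC(OC)(OC)C(O)(C/C=C\I)C/C=C\I | intermediate
7 | (5Z)-3-hydroxy-6-iodo-3-[(2Z)-3-iodoprop-2-en-1-yl]hex-5-en-2-one | CC(=O)C(O)(C/C=C\I)C/C=C\I | intermediate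
8 | (5Z)-6-iodo-3-[(2Z)-3-iodoprop-2-en-1-yl]-3-(methoxymethoxy)hex-5-en-2-one | CC(=O)C(C/C=C\I)(C/C=C\I)OCOC | intermediate
9 | 2-[(2Z)-3-iodoprop-2-en-1-yl]-2-(methoxymethoxy)cyclohex-4-en-1-one (racemic) | O=C1CC=CCC1(C/C=C\I)OCOC | intermediate
10 | 5-(methoxymethoxy)bicyclo[3.3.1]nona-2,7-dien-9-one (achiral) | O=C1C2C=CCC1(OCOC)CC=C2 | intermediate
11 | tert-butyl N-[(1R,3S,4R,5R)-4-hydroxy-1-(methoxymethoxy)-9-oxobicyclo[3.3.1]non-6-en-3-yl]carbamate | CC(C)(C)OC(=O)N[C@H]1C[C@@]2(OCOC)C(=O)[C@H](C=CC2)[C@H]1O | intermediate
12 | (1R,3S,4R,5R)-3-amino-1,4-dihydroxybicyclo[3.3.1]non-6-en-9-one hydrochloride (route labels) | [Cl-].[NH3+][C@H]1C[C@@]2(O)C(=O)[C@H](C=CC2)[C@H]1O | intermediate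
13 | (E)-dec-2-enoic acid | CCCCCCC/C=C/C(=O)O | starting material
14 | (2E)-N-[(1R,3S,4R,5R)-1,4-dihydroxy-9-oxobicyclo[3.3.1]non-6-en-3-yl]dec-2-enamide | CCCCCCC/C=C/C(=O)N[C@H]1C[C@@]2(O)C(=O)[C@H](C=CC2)[C@H]1O | intermediate
15 | (2E)-N-[(1S,2R,3S,5S,8R)-8-hydroperoxy-2,5-dihydroxy-9-oxobicyclo[3.3.1]non-6-en-3-yl]dec-2-enamide | CCCCCCC/C=C/C(=O)N[C@H]1C[C@@]2(O)C(=O)[C@H]([C@H](OO)C=C2)[C@H]1O | intermediate
16 | target | CCCCCCC/C=C/C(=O)N[C@H]1C[C@@]2(O)C(=O)[C@H]([C@H](O)[C@@H]3O[C@@H]32)[C@H]1O | target

Total step count: 10. Longest linear sequence: 10 steps (1 → 16).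

Steps most likely to fail

Step 7. The catalyst may discriminate poorly between the two enantiotopic alkenes, because cis-disubstituted alkenes are the weakest substrate class for cinchona–osmium catalysts. N/O regiocontrol may also erode. The fallback sets out from 10 and separates the source of chirality from the C–N bond formation. The same aminohydroxylation without ligand would give 11 together with its enantiomer F4. An immobilised lipase (Candida antarctica lipase B) with vinyl acetate would then acetylate one enantiomer at the C4–OH in a kinetic resolution. This enantiomer is taken here to be 11, which would give the C4 acetate F3. After chromatographic separation from the unreacted alcohol, K2CO3/MeOH would release the alcohol from the acetate and rejoin the route at 11.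

Step 6. The base may dehydroiodinate the (Z)-vinyl iodides to alkynes. The first-formed β,γ-enone may drift into conjugation. The sequence may also stall after the first ring, because the second closure needs both substituents axial. The fallback sets out from 8 and closes the rings one at a time, through preformed and isolated enol silanes under base-free conditions. TMSOTf/Et3N would give the trimethylsilyl enol ether F1. Pd-catalysed coupling through the tin enolate formed with Bu3SnF would then give 9, now isolated. A second silylation would give the trimethylsilyl dienol ether F2, and the same coupling at its α-carbon would rejoin the route at 10.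

Step 10. The ene reaction of a 1,2-disubstituted alkene may be sluggish, so that bleaching of the sensitiser, slow photo-oxidation of the side chain or incomplete oxygen transfer take over. The fallback sets out from 14 and replaces the pericyclic oxygenation by an epoxide-to-allylic-alcohol transposition. TESOTf/2,6-lutidine would give the C1,C4-bis(triethylsilyl) ether F5. Dimethyldioxirane would epoxidise the isolated alkene from the exo face to give the 6,7-epoxide F6. Et2Al(TMP) would coordinate the epoxide oxygen and remove the syn exo H on C8, the only one allowed by Bredt's rule, to give the C6 allylic alcohol F7. VO(acac)2/tBuOOH would give the epoxy alcohol F8, and HF·pyridine would rejoin the route at 16.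

Further compounds
F1 | step 6 | (1Z,6Z)-1,7-diiodo-4-(methoxymethoxy)-4-[1-(trimethylsilyloxy)ethenyl]hepta-1,6-diene (trimethylsilyl enol ether of 8) | C=C(O[Si](C)(C)C)C(C/C=C\I)(C/C=C\I)OCOC
F2 | step 6 | trimethylsilyl dienol ether of 9, {6-[(2Z)-3-iodoprop-2-en-1-yl]-6-(methoxymethoxy)cyclohexa-1,3-dien-1-yl}oxy(trimethyl)silane | C[Si](C)(C)OC1=CC=CCC1(C/C=C\I)OCOC
F3 | step 7 | C4 acetate of 11 | CC(C)(C)OC(=O)N[C@H]1C[C@@]2(OCOC)C(=O)[C@H](C=CC2)[C@H]1OC(C)=O
F4 | step 7 | enantiomer of 11 | CC(C)(C)OC(=O)N[C@@H]1C[C@]2(OCOC)C(=O)[C@@H](C=CC2)[C@@H]1O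
F5 | step 10 | C1,C4-bis(triethylsilyl) ether of 14 | CCCCCCC/C=C/C(=O)N[C@H]1C[C@@]2(O[Si](CC)(CC)CC)C(=O)[C@H](C=CC2)[C@H]1O[Si](CC)(CC)CC
F6 | step 10 | exo-6,7-epoxide of F5 | CCCCCCC/C=C/C(=O)N[C@H]1C[C@@]2(O[Si](CC)(CC)CC)C(=O)[C@H]([C@@H]3O[C@@H]3C2)[C@H]1O[Si](CC)(CC)CC
F7 | step 10 | C6-exo allylic alcohol (C7=C8), C1,C4-bis(triethylsilyl) ether | CCCCCCC/C=C/C(=O)N[C@H]1C[C@@]2(O[Si](CC)(CC)CC)C(=O)[C@H]([C@H](O)C=C2)[C@H]1O[Si](CC)(CC)CC
F8 | step 10 | C1,C4-bis(triethylsilyl) ether of the target | CCCCCCC/C=C/C(=O)N[C@H]1C[C@@]2(O[Si](CC)(CC)CC)C(=O)[C@H]([C@H](O)[C@@H]3O[C@@H]32)[C@H]1O[Si](CC)(CC)CC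
A1 | direct plan | L-o-tyrosine | N[C@@H](Cc1ccccc1O)C(=O)O
A2 | direct plan | N-decenoyl, O-TBS o-quinol (6-alkyl-6-hydroxycyclohexa-2,4-dienone) | CCCCCCC/C=C/C(=O)N[C@H](CO[Si](C)(C)C(C)(C)C)C[C@@]1(O)C(=O)C=CC=C1
A3 | direct plan | epoxy-enone α-acylamino aldehyde | CCCCCCC/C=C/C(=O)N[C@H](C=O)C[C@@]1(O)C(=O)[C@@H]2O[C@@H]2C=C1
A4 | direct plan | bicyclo[3.3.1]nonenone allylic diol (C7=C8, free C1-, C4- and C6-OH) | CCCCCCC/C=C/C(=O)N[C@H]1C[C@@]2(O)C(=O)[C@H]([C@H](O)C=C2)[C@H]1O
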